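The target is what I watch, and each target uses one nucleophile.

| flask | electrophile | nucleophile | free base | protic impurity | remark | time |
|---|---|---|---|---|---|---|
| south | 0.52 M | 0.416 M | 0.52 M | 0.017 M | run made earlier |  |
| south-east | 0.52 M | 0.416 M | 0.52 M | 0.039 M | run made earlier |  |
| flask | 0.52 M | 0.416 M | 0.520 M | 0.0260 M |  | 8.0 h |

| run | time / h | electrophile / % | target / % |
|---|---|---|---|
| south | 2.50 | 24.9 | 77.9 |
| south | 5.00 | 23.2 | 77.9 |
| south | 8.00 | 21.4 | 77.2 |
| south | 10.0 | 22.0 | 76.8 |
| south-east | 1.33 | 32.4 | 68.8 |
| south-east | 3.00 | 25.2 | 73.2 |
| south-east | 6.00 | 26.2 | 74.5 |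
| south-east | 10.0 | 24.9 | 73.4 |

(scatter of a reading: 1 percentage point)

- part of the electrophile that has reacted at 8.0 h
- share of the unused nucleophile that is free and not bound as protonated nucleophile, at 8.0 h

- the numbers in the tables scatter by 1 percentage point (one standard deviation)
- the earlier runs do not show how much of nucleophile is bound; that part of a forecast is a guess

1. Nucleophile and electrophile: the nucleophile is the limiting reagent, so by hand [nucleophile] over [electrophile] sets a ceiling of 80.0 % target in the flask. No run changes these two charges.

2. Time: the south run reads 77.9 % target at 2.50 h and 76.8 % at 10.0 h, with a scatter of 1 percentage point.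

3. Free base: both runs hold it at 0.52 M, so they say nothing of it.

4. Protic impurity: the plateau is 77.4 % in the south run and 73.7 % in the south-east run. If the shortfall went to the impurity, 78.0 % and 84.0 % of the impurity were used.

5. The zero of my scale: if a nucleophile took electrophile and impurity with equal ease, the same share of each would remain, however much nucleophile is free at the moment. Then ln(share of impurity left) over ln(share of electrophile left) is 1. The south run reads 1.02 and the south-east run 1.37, both read through a scatter of 1 point. I carry their mean, 1.19, as S, the selectivity factor: that same ratio of logarithms.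

6. My reckoning for the flask: I take the ceiling, subtract the nucleophile lost to impurity, and put the result back in. This gives 75.7 %, then 75.9 %. For the free share I have no reckoning.

The forecast says 76 % reacted and 5 % free, holding that “nearly all the unused nucleophile must be bound”.

The flask gives 75.9 % reacted and 91.6 % of the unused nucleophile free at 8.0 h.

nucleophile + protic impurity → quenched reagent (k = 0.651 M⁻¹ min⁻¹); electrophile + nucleophile → acid set free + target (k = 0.537 M⁻¹ min⁻¹); nucleophile + acid set free ⇌ protonated nucleophile, settled at all times (K = 41.0 M⁻¹); acid set free + free base ⇌ salt of the base (K = 31000 M⁻¹, k = 0.0761 M⁻¹ min⁻¹); target → over-reaction product (k = 4.02 × 10⁻⁶ min⁻¹) Of the nucleophile charged, 0 % is left in the flask, and protonated nucleophile stands at 1.65 × 10⁻¹⁰ M at 8.00 h. With 24 % of the electrophile left in the flask, S puts the impurity left at 18.3 %, and the flask holds 18 %. The neighbour with 0.88 M of electrophile keeps 54 % of it, so S puts its impurity left at 48.0 %, and that flask holds 48 %.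

(The runs are calculated for substances that don't exist; the scatter is artificial.)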